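**Assumption:** (S)-4-benzyl-2-oxazolidinone is bought and used as a recoverable chiral auxiliary (none of its atoms reach the target). The target is the trans-(2S,3R) acid, with an E alkene.

## Retrosynthetic overview

1. Target ⇒ Heck disconnection at C5 of the benzofuran: bromo-dihydrobenzofuran + acrylic acid.
2. The dihydrofuran ring is the only ring formed (both benzene rings come intact from catechol). It is closed by acid-mediated MOM removal and benzylic C–O cyclisation of a 1,3-diol; C2 is set trans to C3.
3. Diol ⇒ Evans aldol (C2–C3 bond, sets C3) between a ring-B arylacetyl oxazolidinone and O-MOM-vanillin, then reductive auxiliary removal. This is the convergent fragment coupling.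
4. Arylacetyl imide ⇒ ortho-selective Br/Mg exchange of a dibromoguaiacol MOM ether and Negishi-type coupling with a bromoacetyl auxiliary. Aldehyde ⇒ para-bromination, MOM protection and formylation of guaiacol.

## Route

**Step 1**
Reactants: 1 catechol
Product: 2 guaiacol (2-methoxyphenol)
Conditions: MeI (1.0 equiv), K2CO3, acetone, reflux; veratrole removed by NaOH extraction
Reagents that add atoms: iodomethane, CI
Why: Williamson mono-O-methylation; the second OH is less acidic and hydrogen-bonded, so the mono-ether is the main product and is separable from di-ether and catechol.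

**Step 2**
Reactants: 2 guaiacol
Product: 3 2,4-dibromo-6-methoxyphenol
Conditions: NBS (2.05 equiv), i-Pr2NH (10 mol %), CH2Cl2, 0 °C → rt
Reagents that add atoms: N-bromosuccinimide, O=C1CCC(=O)N1Br
Why: electrophilic aromatic bromination in which the OH (amine-assisted ortho delivery, then para) outcompetes OMe as director.

**Step 3**
Reactants: 3 2,4-dibromo-6-methoxyphenol
Product: 4 1,5-dibromo-3-methoxy-2-(methoxymethoxy)benzene
Conditions: NaH, MOMCl, THF/DMF, 0 °C → rt
Reagents that add atoms: chloromethyl methyl ether, COCCl
Why: O-alkylation of the phenoxide; MOM protects the phenol, directs the next metalation and is acid-labile for the cyclisation step.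

**Step 4**
Reactants: 5 (S)-4-benzyloxazolidin-2-one; 6 bromoacetyl bromide
Product: 7 (S)-4-benzyl-3-(2-bromoacetyl)oxazolidin-2-one
Conditions: n-BuLi, THF, −78 °C; then 6, −78 → 0 °C
Reagents that add atoms: none
Why: N-acylation of the lithiated oxazolidinone by the acid bromide; the stereocentre is untouched.

**Step 5**
Reactants: 4 1,5-dibromo-3-methoxy-2-(methoxymethoxy)benzene; 7 (S)-4-benzyl-3-(2-bromoacetyl)oxazolidin-2-one
Product: 8 (S)-4-benzyl-3-{2-[5-bromo-3-methoxy-2-(methoxymethoxy)phenyl]acetyl}oxazolidin-2-one
Conditions: i-PrMgCl·LiCl, THF, −15 °C → rt; ZnCl2; then 7, Pd(OAc)2 (3 mol %), P(o-tol)3 (9 mol %), THF, rt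
Reagents that add atoms: none
Why: chelation-controlled Br/Mg exchange at the bromide ortho to OMOM, transmetalation to zinc, then Negishi-type arylation of the α-bromo imide; Pd(0) adds to the α-bromocarbonyl far faster than to the electron-rich para aryl bromide.

**Step 6**
Reactants: 2 guaiacol
Product: 9 4-bromo-2-methoxyphenol
Conditions: NBS (1.0 equiv), MeCN, 0 °C
Reagents that add atoms: N-bromosuccinimide, O=C1CCC(=O)N1Br
Why: amine-free electrophilic bromination of the phenol goes para to OH.

**Step 7**
Reactants: 9 4-bromo-2-methoxyphenol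
Product: 10 4-bromo-2-methoxy-1-(methoxymethoxy)benzene
Conditions: MOMCl, i-Pr2NEt, CH2Cl2, 0 °C → rt
Reagents that add atoms: chloromethyl methyl ether, COCCl
Why: standard phenol MOM protection, stable to the organolithium and boron enolate steps.

**Step 8**
Reactants: 10 4-bromo-2-methoxy-1-(methoxymethoxy)benzene
Product: 11 3-methoxy-4-(methoxymethoxy)benzaldehyde
Conditions: n-BuLi, THF, −78 °C; DMF; aq. NH4Cl
Reagents that add atoms: N,N-dimethylformamide, CN(C)C=O
Why: Li–Br exchange and formylation of the aryllithium (Bouveault-type) puts the aldehyde exactly where the bromine was.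

**Step 9**
Reactants: 8 arylacetyl imide; 11 3-methoxy-4-(methoxymethoxy)benzaldehyde
Product: 12 (S)-4-benzyl-3-{(2S,3S)-2-[5-bromo-3-methoxy-2-(methoxymethoxy)phenyl]-3-hydroxy-3-[3-methoxy-4-(methoxymethoxy)phenyl]propanoyl}oxazolidin-2-one
Conditions: Bu2BOTf, i-Pr2NEt, CH2Cl2, −78 → 0 °C; 11, −78 → 0 °C; pH 7 buffer, MeOH, H2O2
Reagents that add atoms: none
Why: Evans boron syn-aldol via the Z-enolate and a Zimmerman–Traxler transition state; the (S)-benzyl auxiliary sets the α-aryl carbon as 2S (the future C3, R in the target), and the carbinol configuration is not critical because it is reset in step 11.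

**Step 10**
Reactants: 12 aldol adduct
Product: 13 (1S,2R)-2-[5-bromo-3-methoxy-2-(methoxymethoxy)phenyl]-1-[3-methoxy-4-(methoxymethoxy)phenyl]propane-1,3-diol (auxiliary 5 recovered)
Conditions: LiBH4, THF, MeOH (1 equiv), 0 °C
Reagents that add atoms: none
Why: chemoselective reductive cleavage of the N-acyl oxazolidinone to the primary alcohol; after this the α-carbon is no longer enolisable, and ArBr and MOM are inert.

**Step 11**
Reactants: 13 diol
Product: 14 4-[(2S,3R)-5-bromo-3-(hydroxymethyl)-7-methoxy-2,3-dihydro-1-benzofuran-2-yl]-2-methoxyphenol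
Conditions: HCl (about 1.25 M, from AcCl) in MeOH/THF, 0 °C → rt
Reagents that add atoms: none
Why: acetal hydrolysis removes both MOM groups, and the p-oxybenzylic alcohol ionises (SN1, quinone-methide-like cation) and is trapped 5-exo by the ring-B phenol; C2 forms trans to the C3 CH2OH under thermodynamic control, giving 2S.

**Step 12**
Reactants: 14 bromo-dihydrobenzofuran; 15 acrylic acid
Product: 16 (E)-3-[(2S,3R)-2-(4-hydroxy-3-methoxyphenyl)-3-(hydroxymethyl)-7-methoxy-2,3-dihydro-1-benzofuran-5-yl]prop-2-enoic acid (target)
Conditions: Pd(OAc)2 (5 mol %), P(o-tol)3 (10 mol %), Et3N, DMF, 90 °C; acidic work-up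
Reagents that add atoms: none
Why: Mizoroki–Heck coupling of the unhindered aryl bromide with acrylic acid gives the E-cinnamic acid directly; free OH groups are tolerated and neither stereocentre is acidic.

## Compound list

1 | catechol | Oc1ccccc1O | starting material
2 | guaiacol | COc1ccccc1O | intermediate
3 | 2,4-dibromo-6-methoxyphenol | COc1cc(Br)cc(Br)c1O | intermediate
4 | 1,5-dibromo-3-methoxy-2-(methoxymethoxy)benzene | COCOc1c(Br)cc(Br)cc1OC | intermediate
5 | (S)-4-benzyloxazolidin-2-one | O=C1N[C@@H](Cc2ccccc2)CO1 | starting material (recoverable chiral auxiliary, reagent)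
6 | bromoacetyl bromide | O=C(Br)CBr | starting material
7 | (S)-4-benzyl-3-(2-bromoacetyl)oxazolidin-2-one | O=C(CBr)N1[C@@H](Cc2ccccc2)COC1=O | intermediate
8 | (S)-4-benzyl-3-{2-[5-bromo-3-methoxy-2-(methoxymethoxy)phenyl]acetyl}oxazolidin-2-one | COCOc1c(CC(=O)N2[C@@H](Cc3ccccc3)COC2=O)cc(Br)cc1OC | intermediate
9 | 4-bromo-2-methoxyphenol | COc1cc(Br)ccc1O | intermediate
10 | 4-bromo-2-methoxy-1-(methoxymethoxy)benzene | COCOc1ccc(Br)cc1OC | intermediate
11 | 3-methoxy-4-(methoxymethoxy)benzaldehyde | COCOc1ccc(C=O)cc1OC | intermediate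
12 | (2S,3S) Evans syn-aldol adduct on the (S)-auxiliary | COCOc1ccc([C@@H](O)[C@@H](C(=O)N2[C@@H](Cc3ccccc3)COC2=O)c2cc(Br)cc(OC)c2OCOC)cc1OC | intermediate
13 | (1S,2R)-2-[5-bromo-3-methoxy-2-(methoxymethoxy)phenyl]-1-[3-methoxy-4-(methoxymethoxy)phenyl]propane-1,3-diol | COCOc1ccc([C@@H](O)[C@@H](CO)c2cc(Br)cc(OC)c2OCOC)cc1OC | intermediate
14 | 4-[(2S,3R)-5-bromo-3-(hydroxymethyl)-7-methoxy-2,3-dihydrobenzofuran-2-yl]-2-methoxyphenol | COc1cc([C@H]2Oc3c(OC)cc(Br)cc3[C@@H]2CO)ccc1O | intermediate
15 | acrylic acid | C=CC(=O)O | starting material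
16 | (E)-3-[(2S,3R)-2-(4-hydroxy-3-methoxyphenyl)-3-(hydroxymethyl)-7-methoxy-2,3-dihydrobenzofuran-5-yl]acrylic acid | COc1cc([C@H]2Oc3c(OC)cc(/C=C/C(=O)O)cc3[C@@H]2CO)ccc1O | target

## Count

Total steps: 12.
Longest linear sequence: 8 (steps 1 → 2 → 3 → 5 → 9 → 10 → 11 → 12). Steps 4 and 6–8 are side branches.

## Steps most likely to fail, with fallbacks

- **Step 5** (site-selective metalation and Negishi coupling with an α-bromo imide; risks are reduction to the N-acetyl imide or coupling at the para bromide). Fallback: trap the aryl-magnesium with ethylene oxide (CuI cat.) to give the 2-arylethanol, oxidise it to the arylacetic acid (TEMPO/NaOCl/NaClO2), and N-acylate lithiated 5 through the pivaloyl mixed anhydride.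
- **Step 9** (hindered α-aryl boron enolate plus an electron-rich, poorly electrophilic aldehyde; risks are low conversion and retro-aldol). Fallback: replace the aldol with a Rh(II)-carbenoid route. O-benzylate the ring-B (2-hydroxyaryl)acetate with the ring-A benzyl bromide, carry out diazo transfer, then asymmetric intramolecular C–H insertion (Rh2(R-PTTL)4) to the cis-dihydrobenzofuran ester. Epimerise to trans with NaOMe and reduce with LiBH4.
- **Step 11** (cationic cyclisation; risks are benzylic methyl ether stalling, stilbene formation with loss of C3 integrity, or cis/trans mixtures). Fallback: switch to quinone-methide chemistry. TMSBr converts the benzylic alcohol to the bromide and cleaves the MOM groups; aqueous NaHCO3 then generates the p-quinone methide, which undergoes trans-selective intramolecular phenoxide 1,6-addition.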